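**Plan**

Numbering: oxane O1, C2 (CMe2), C3 (CHBr), C4, C5 (CHOH), C6 (CMe); cyclohexane C1′ (carbinol on C6), C2′, C3′ (CHBr), C4′ (CClMe), C5′, C6′. β is the oxane face carrying C1′ and the C5 oxygen; α is the face of the C6 methyl and the C3 bromine.
Enabling feature: O1 lies between two fully substituted carbons that each bear a methyl group (C2, C6), which is the O/C2/C5 pattern of 2,5-dimethylfuran, and C3–C4–C5 is a three-carbon oxyallyl unit. A [4+3] cycloaddition therefore makes C2–C3 and C5–C6 and closes the oxane without forming any C–O bond.
Cuts, in retrosynthetic order: C4′–Cl and C3′–Br (back to a cyclohexene via a C1′–O–C4′ bromo ether), C3′=C4′ (ring-closing metathesis), C1′–C2′ and C1′–C6′ (two Grignard additions), C3–Br (from the β-alcohol), C1′ and the β-methyl on C2 rejoined as an etheno bridge, then C2–C3 and C5–C6.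
Forward order of rings: the oxane forms first, inside an 8-oxabicyclo[3.2.1]octenone. The bridge is then cleaved, one arm becomes the second C2 methyl, the C4 ketone is exchanged for the C3 bromide, and the other arm (C1′) is grown into the cyclohexane, which is halogenated last.
Stereochemistry: C5 and C6 (and C2 transiently) come from the cycloaddition under a 1-phenylethyl auxiliary. C3 comes from a tethered syn hydrosilylation on the β face followed by SN2 inversion, and C1′ from Felkin–Anh allylation. C3′ and C4′ come from bromoetherification through the axial C1′ hydroxyl and a retentive, bromine-assisted exchange of that ether oxygen for chloride.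

Key step: step 3

Assumption: the (S)-configured auxiliary is taken to lead to the (1R,2S,5R) cycloadduct. If induction runs the other way, (R)-1-phenylethanol is used and nothing else changes.

**Step 1**
Reactants: 1 pyruvaldehyde dimethyl acetal; 2 (S)-1-phenylethanol
Product: 3 1,1-bis[(S)-1-phenylethoxy]propan-2-one
Conditions: 2 (2.2 equiv), p-TsOH (cat.), cyclohexane, 5 Å MS, 60 °C (MeOH removed)
Reagents that add atoms: none
Why: Acid-catalysed transacetalisation driven by removal of methanol should exchange both methoxy groups, and the carbinol C–O bonds of 2 are not broken, so both auxiliary stereocentres are retained.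

**Step 2**
Reactants: 3 1,1-bis[(S)-1-phenylethoxy]propan-2-one
Product: 4 2-(triethylsilyloxy)acrolein bis[(S)-1-phenylethyl] acetal
Conditions: TESOTf, Et3N, Et2O, 0 °C
Reagents that add atoms: triethylsilyl triflate CC[Si](CC)(CC)OS(=O)(=O)C(F)(F)F
Why: Soft enolisation with a silyl triflate and an amine removes a methyl proton rather than the hindered acetal C–H and should give the terminal silyl enol ether.

**Step 3**
Reactants: 4 2-(triethylsilyloxy)acrolein bis[(S)-1-phenylethyl] acetal; 5 2,5-dimethylfuran
Product: 7 (1R,2S,5R)-1,5-dimethyl-2-[(S)-1-phenylethoxy]-8-oxabicyclo[3.2.1]oct-6-en-3-one, via siloxyallyl cation 6 (not isolated)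
Conditions: 5 (3 equiv), TMSOTf (10 mol %), CH2Cl2, −95 → −78 °C
Reagents that add atoms: none
Why: Catalytic TMSOTf removes one of the two equivalent 1-phenylethoxy groups of 4 and leaves the Z (W-shaped) cation 6, which bonds through its two termini to C2 and C5 of 5; loss of the silyl group from the carbonyl oxygen regenerates silyl triflate, and the expelled alkoxide ends as its TES ether. The closest known reaction type is the low-temperature [4+3] cycloaddition of furans with alkoxy-substituted 2-siloxyallyl cations generated from chiral α-ketoacetal enol ethers. The ring closure is a (4π+2π) cycloaddition, concerted or as two rapid C–C bond formations, that builds the seven-membered carbocycle in one event; the furan oxygen bridges it, so the oxane (O1, C2–C6) and the 2,5-dihydrofuran holding the etheno bridge arise together through the bonds C5–C6 and C2–C3. C2 and C6 are fixed relative to each other by suprafacial addition to the furan, and C5 by the Z geometry of 6 combined with the compact (endo) transition state, which places the alkoxy group equatorial, on the bridge side of the oxane. The absolute sense comes from the 1-phenylethyl group, which shields one face of 6. The step needs face selectivity on the cation and an equatorial C5 substituent but no regioselectivity, because 5 is symmetrical; the low temperature, the preferred conformation of the auxiliary and, if needed, base equilibration of an axial C5 epimer secure them.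

**Step 4**
Reactants: 7 cycloadduct ketone
Product: 8 1,5-dimethyl-4-[(S)-1-phenylethoxy]-8-oxabicyclo[3.2.1]octa-2,6-dien-3-yl triflate (ring stereocentres as in 7)
Conditions: KHMDS, THF, −78 °C; PhNTf2, −78 → 0 °C
Reagents that add atoms: N-phenylbis(trifluoromethanesulfonimide) O=S(=O)(N(c1ccccc1)S(=O)(=O)C(F)(F)F)C(F)(F)F
Why: Kinetic deprotonation by a hindered amide takes the exo proton of the C3 methylene rather than the alkoxy-bearing C5–H, and O-sulfonylation should give the C3=C4 enol triflate, an electron-poor mask for the later alkene.

**Step 5**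
Reactants: 8 enol triflate
Product: 10 2β,6β-bis(hydroxymethyl)-2α,6α-dimethyl-5β-[(S)-1-phenylethoxy]-5,6-dihydro-2H-pyran-4-yl triflate, via dialdehyde 9 (not isolated)
Conditions: O3, CH2Cl2/MeOH, −78 °C (Sudan III end-point); NaBH4, −78 °C → rt
Reagents that add atoms: ozone [O-][O+]=O
Why: In this ozonolysis with reductive work-up the electrophilic ozone should select the strained, electron-richer etheno bridge over the triflate-deactivated C3=C4 bond, and borohydride carries 9 on to the diol without touching a stereocentre.

**Step 6**
Reactants: 10 diol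
Product: 11 5β-hydroxy-2β,6β-bis(hydroxymethyl)-2α,6α-dimethyl-5,6-dihydro-2H-pyran-4-yl triflate
Conditions: TFA, Et3SiH, CH2Cl2, 0 °C; aq NaHCO3
Reagents that add atoms: none
Why: In this ionic hydrogenolysis the 1-phenylethyl cation forms about as easily as tert-butyl and is trapped by the silane, while the ring C–O bonds are deactivated by β-oxygen atoms and by the triflate, and hydrogenation, which would endanger the enol triflate, is avoided.

**Step 7**
Reactants: 11 triol
Product: 12 benzylidene acetal of 11 across C5β–O and C6β–CH2O (1,3-dioxane cis-fused at C5–C6, phenyl equatorial), C2β–CH2OH free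
Conditions: PhCH(OMe)2, CSA (cat.), CH2Cl2, rt
Reagents that add atoms: benzaldehyde dimethyl acetal COC(OC)c1ccccc1
Why: In this thermodynamic acetalisation only the C5–OH/C1′–OH pair is a 1,3-diol, so a single 1,3-dioxane with equatorial phenyl should form, which distinguishes the two arms; the new acetal centre is removed again in step 13.

**Step 8**
Reactants: 12 benzylidene acetal triflate
Product: 13 benzylidene-protected 2β-(hydroxymethyl)-2α,6α-dimethyl-5,6-dihydro-2H-pyran (C3=C4 alkene)
Conditions: Pd(OAc)2 (5 mol %), PPh3, HCO2H, Et3N, DMF, 60 °C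
Reagents that add atoms: none
Why: Palladium-catalysed formate reduction of an enol triflate replaces OTf by H under conditions that a free primary alcohol and the acetal tolerate.

**Step 9**
Reactants: 13 homoallylic alcohol
Product: 16 benzylidene-protected 3β-hydroxy-2β-(hydroxymethyl)-2α,6α-dimethyloxane, via dimethylsilyl ether 14 (not isolated), via oxasilolane 15 (not isolated)
Conditions: (HMe2Si)2NH, 40 °C, evaporate; Pt2(dvs)3 (0.5 mol %), toluene, 60 °C; 30% H2O2, KF, KHCO3, THF/MeOH, rt
Reagents that add atoms: hydrogen peroxide OO; 1,1,3,3-tetramethyldisilazane C[SiH](C)N[SiH](C)C (its silicon stays only in 14 and 15)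
Why: In this intramolecular hydrosilylation and Tamao oxidation of a homoallylic alcohol the β-oriented tether allows only 5-exo syn delivery of silicon to C3 and hydrogen to C4 on the β face, and oxidation with retention gives the C3 β-alcohol; this avoids hydride opening of a C3–C4 epoxide, where attack at C4 would have to pass between the C2 and C6 substituents.

**Step 10**
Reactants: 16 diol
Product: 17 benzylidene-protected 2β-(iodomethyl)-2α,6α-dimethyloxan-3β-ol
Conditions: I2, PPh3, imidazole, toluene, 70 °C
Reagents that add atoms: iodine II
Why: Garegg–Samuelsson iodination should select the primary alcohol, because the C3 hydroxyl is secondary, axial and flanked by a quaternary carbon.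

**Step 11**
Reactants: 17 iodide
Product: 18 benzylidene-protected 2,2,6α-trimethyloxan-3β-ol
Conditions: Bu3SnH, AIBN (cat.), toluene, 80 °C
Reagents that add atoms: none
Why: Radical-chain dehalogenation is indifferent to the neopentyl position, turns the arm into the second C2 methyl and removes the temporary C2 stereocentre.

**Step 12**
Reactants: 18 C3 β-alcohol
Product: 19 benzylidene-protected 3α-bromo-2,2,6α-trimethyloxane
Conditions: CBr4, PPh3, 2,6-lutidine, toluene, 80 °C
Reagents that add atoms: carbon tetrabromide BrC(Br)(Br)Br
Why: Appel bromination of the only free hydroxyl proceeds by SN2 displacement of the axial oxyphosphonium group from the α face and should give the equatorial C3 bromide of the target with inversion, a displacement known for 2,2,6-trisubstituted oxan-3-ols.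

**Step 13**
Reactants: 19 bromide
Product: 20 5β-benzyloxy-3α-bromo-6β-(hydroxymethyl)-2,2,6α-trimethyloxane
Conditions: DIBAL-H, CH2Cl2, −78 → 0 °C; Rochelle salt
Reagents that add atoms: none
Why: In this reductive benzylidene opening the aluminium binds the less hindered primary oxygen and hydride goes to the oxocarbenium ion left on O5, which leaves the benzyl group on C5 and frees C1′H2OH.

**Step 14**
Reactants: 20 primary alcohol
Product: 21 5β-benzyloxy-3α-bromo-2,2,6α-trimethyloxane-6β-carbaldehyde
Conditions: Dess–Martin periodinane, CH2Cl2, rt
Reagents that add atoms: none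
Why: Dess–Martin oxidation gives a non-enolisable α-quaternary aldehyde under neutral conditions that leave the bromide and benzyl ether alone.

**Step 15**
Reactants: 21 aldehyde; 22 4-bromo-2-methylbut-1-ene
Product: 24 1-(oxan-6β-yl)-4-methylpent-4-en-1-ol (both C1′ epimers), via 3-methylbut-3-enylmagnesium bromide 23 (not isolated)
Conditions: 22, Mg, THF, rt; then 21, THF, −78 → 0 °C
Reagents that add atoms: magnesium [Mg] (only in 23)
Why: Grignard addition brings in C6′, C5′, C4′ and its methyl, and the configuration of the new carbinol is irrelevant because it is oxidised in the next step.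

**Step 16**
Reactants: 24 secondary alcohol
Product: 25 1-(oxan-6β-yl)-4-methylpent-4-en-1-one
Conditions: Dess–Martin periodinane, CH2Cl2, rt
Reagents that add atoms: none
Why: Dess–Martin oxidation converts both epimers into one ketone without moving the 1,1-disubstituted alkene.

**Step 17**
Reactants: 25 ketone; 26 allylmagnesium bromide
Product: 27 (1′R)-4-(oxan-6β-yl)-7-methylocta-1,7-dien-4-ol
Conditions: 26, Et2O/CH2Cl2, −78 °C
Reagents that add atoms: none
Why: Felkin–Anh addition, with the C6–O1 bond anti to the incoming allyl group and the nucleophile passing the C6 methyl, should set C1′ as R; magnesium bridging the carbonyl and the C5 benzyloxy oxygen holds the same rotamer, and O1, buried between two quaternary carbons, is a poor chelating donor.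

**Step 18**
Reactants: 27 diene
Product: 28 (1′R)-4′-methyl-1′-(oxan-6β-yl)cyclohex-3′-en-1′-ol
Conditions: Grubbs II (5 mol %), CH2Cl2, 40 °C
Reagents that add atoms: none
Why: Ring-closing metathesis of a monosubstituted with a 1,1-disubstituted alkene closes the six-membered ring at C3′=C4′ and tolerates the free tertiary alcohol.

**Step 19**
Reactants: 28 cyclohexenol
Product: 29 4-(oxan-6β-yl)-2-endo-bromo-1-methyl-7-oxabicyclo[2.2.1]heptane (C1′–O–C4′ ether, Br on C3′ cis to the oxanyl group)
Conditions: NBS, 4 Å MS, CH2Cl2, 0 °C, dark
Reagents that add atoms: N-bromosuccinimide O=C1CCC(=O)N1Br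
Why: In this intramolecular bromoetherification bromonium formation is reversible and only the ion on the face opposite the axial C1′ hydroxyl can be captured, by attack of that oxygen on the tertiary C4′ through a boat, which puts bromine at C3′ and oxygen at C4′ on the faces the target needs; direct BrCl addition is avoided because Fürst–Plattner (diaxial) opening in the conformationally locked ring would give the other anti adduct.

**Step 20**
Reactants: 29 bromo ether
Product: 30 target, (2S,3R,5R)-5-bromo-2-[(1R,3S,4S)-3-bromo-4-chloro-1-hydroxy-4-methylcyclohexyl]-2,6,6-trimethyloxan-3-ol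
Conditions: BCl3 (4 equiv), CH2Cl2, −78 → −30 °C; MeOH, aq NaHCO3
Reagents that add atoms: boron trichloride ClB(Cl)Cl
Why: Proposed new method: BCl3 should bind the exposed, strained bridge oxygen, the C4′–O bond ionises with help from the antiperiplanar endo bromine on C3′, and the bromonium ion, closed on the bromine face, takes chloride from the neighbouring borate at the tertiary C4′ on the face the oxygen has just left, so oxygen is exchanged for chlorine with retention and the ring relaxes to the chair with Br and Cl equatorial, while excess reagent cleaves the C5 benzyl ether; the closest known reaction types are boron trihalide cleavage of tertiary and benzyl ethers, hydrogen chloride opening of 1,4-cineole to tertiary chlorides and retentive substitution of β-bromo derivatives through bromonium ions, and the C1′–O and O1–C6 bonds are held back by β-oxygen atoms while O1 is shielded by two quaternary carbons.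

**Compound list**

1 | pyruvaldehyde dimethyl acetal | CC(=O)C(OC)OC | starting material
2 | (S)-1-phenylethanol | C[C@H](O)c1ccccc1 | starting material
3 | 1,1-bis[(S)-1-phenylethoxy]propan-2-one | CC(=O)C(O[C@@H](C)c1ccccc1)O[C@@H](C)c1ccccc1 | intermediate
4 | 2-(triethylsilyloxy)acrolein bis[(S)-1-phenylethyl] acetal | C=C(O[Si](CC)(CC)CC)C(O[C@@H](C)c1ccccc1)O[C@@H](C)c1ccccc1 | intermediate
5 | 2,5-dimethylfuran | Cc1ccc(C)o1 | starting material
6 | (Z)-1-[(S)-1-phenylethoxy]-2-(triethylsilyloxy)allyl cation | [CH2+]/C(O[Si](CC)(CC)CC)=C/O[C@@H](C)c1ccccc1 | intermediate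
7 | (1R,2S,5R)-1,5-dimethyl-2-[(S)-1-phenylethoxy]-8-oxabicyclo[3.2.1]oct-6-en-3-one | C[C@@]12C=C[C@@](C)(O1)[C@H](O[C@@H](C)c1ccccc1)C(=O)C2 | intermediate
8 | C3=C4 enol triflate of 7 | C[C@@]12C=C[C@@](C)(O1)[C@H](O[C@@H](C)c1ccccc1)C(OS(=O)(=O)C(F)(F)F)=C2 | intermediate
9 | 2β,6β-diformyl dihydropyranyl triflate | C[C@@]1(C=O)O[C@](C)(C=O)[C@H](O[C@@H](C)c2ccccc2)C(OS(=O)(=O)C(F)(F)F)=C1 | intermediate
10 | 2β,6β-bis(hydroxymethyl) dihydropyranyl triflate, C5β-O-(S)-1-phenylethyl | C[C@@]1(CO)O[C@](C)(CO)[C@H](O[C@@H](C)c2ccccc2)C(OS(=O)(=O)C(F)(F)F)=C1 | intermediate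
11 | 5β-hydroxy-2β,6β-bis(hydroxymethyl) dihydropyranyl triflate | C[C@@]1(CO)O[C@](C)(CO)[C@H](O)C(OS(=O)(=O)C(F)(F)F)=C1 | intermediate
12 | C5–O/C1′–O benzylidene acetal of 11 | C[C@@]1(CO)O[C@]2(C)CO[C@H](c3ccccc3)O[C@@H]2C(OS(=O)(=O)C(F)(F)F)=C1 | intermediate
13 | benzylidene-protected C3=C4 alkene with C2β-CH2OH | C[C@@]1(CO)O[C@]2(C)CO[C@H](c3ccccc3)O[C@@H]2C=C1 | intermediate
14 | dimethylsilyl ether of 13 | C[C@@]1(CO[SiH](C)C)O[C@]2(C)CO[C@H](c3ccccc3)O[C@@H]2C=C1 | intermediate
15 | 1,2-oxasilolane cis-fused at C2–C3 (C3β–SiMe2–O–CH2–C2) | C[C@@]1(CO[Si]4(C)C)O[C@]2(C)CO[C@H](c3ccccc3)O[C@@H]2C[C@@H]14 | intermediate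
16 | benzylidene-protected 3β-hydroxy-2β-(hydroxymethyl)oxane | C[C@@]1(CO)O[C@]2(C)CO[C@H](c3ccccc3)O[C@@H]2C[C@@H]1O | intermediate
17 | benzylidene-protected 2β-(iodomethyl)oxan-3β-ol | C[C@@]1(CI)O[C@]2(C)CO[C@H](c3ccccc3)O[C@@H]2C[C@@H]1O | intermediate
18 | benzylidene-protected 2,2,6α-trimethyloxan-3β-ol | CC1(C)O[C@]2(C)CO[C@H](c3ccccc3)O[C@@H]2C[C@@H]1O | intermediate
19 | benzylidene-protected 3α-bromo-2,2,6α-trimethyloxane | CC1(C)O[C@]2(C)CO[C@H](c3ccccc3)O[C@@H]2C[C@H]1Br | intermediate
20 | 5β-benzyloxy-3α-bromo-6β-(hydroxymethyl)-2,2,6α-trimethyloxane | CC1(C)O[C@](C)(CO)[C@H](OCc2ccccc2)C[C@H]1Br | intermediate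
21 | 5β-benzyloxy-3α-bromo-2,2,6α-trimethyloxane-6β-carbaldehyde | CC1(C)O[C@](C)(C=O)[C@H](OCc2ccccc2)C[C@H]1Br | intermediate
22 | 4-bromo-2-methylbut-1-ene | C=C(C)CCBr | starting material
23 | 3-methylbut-3-enylmagnesium bromide | C=C(C)CC[Mg]Br | intermediate
24 | C1′ secondary alcohol, both epimers | CC1(C)O[C@](C)(C(O)CCC(C)=C)[C@H](OCc2ccccc2)C[C@H]1Br | intermediate
25 | C1′ ketone | CC1(C)O[C@](C)(C(=O)CCC(C)=C)[C@H](OCc2ccccc2)C[C@H]1Br | intermediate
26 | allylmagnesium bromide | C=CC[Mg]Br | starting material
27 | (1′R)-tertiary alcohol diene | CC1(C)O[C@](C)([C@](O)(CC=C)CCC(C)=C)[C@H](OCc2ccccc2)C[C@H]1Br | intermediate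
28 | (1′R)-4′-methylcyclohex-3′-en-1′-ol | CC1(C)O[C@](C)([C@@]2(O)CCC(C)=CC2)[C@H](OCc3ccccc3)C[C@H]1Br | intermediate
29 | endo-bromo 7-oxabicyclo[2.2.1]heptane (C1′–O–C4′ ether) | CC1(C)O[C@](C)([C@]23CC[C@](C)(O2)[C@@H](Br)C3)[C@H](OCc2ccccc2)C[C@H]1Br | intermediate
30 | CNP0244614.1 | CC1(C)O[C@](C)([C@@]2(O)CC[C@](C)(Cl)[C@@H](Br)C2)[C@H](O)C[C@H]1Br | target

Total step count: 20. Longest linear sequence: 20 steps (1 → 30); 5, 22 and 26 enter as purchased.

**Steps most likely to fail**

Step 20 (labelled step). Three processes could spoil it.
- The Lewis acid may ionise the O1–C2 bond of the oxane, which the C3 bromine can also assist.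
- The bromonium ion may lose a proton.
- The bromonium ion may hand Br+ to chloride before C–Cl bond formation, which would let the halogens re-add in the diaxial sense.

The fallback uses known interhalogen addition; it sets out from 28 and returns at 30. The tertiary alcohol is capped with TMSOTf/2,6-lutidine to give the trimethylsilyl ether F1, which can no longer close the ether bridge and whose axial silyloxy group hinders the face that must stay free of bromine. Tetrabutylammonium dichlorobromate in CH2Cl2 then adds Br and Cl anti and in the Markovnikov sense. The two anti adducts are separated by chromatography, and the wanted one may be the lesser component. The adduct with bromine cis to the oxanyl group, the protected bromochloride F2, is freed from silyl and benzyl groups with BCl3 at −78 °C to give 30.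

Step 12. Elimination towards C4 or migration of the antiperiplanar C2 methyl may overtake substitution at the hindered, neopentyl-type carbinol while the bulky oxyphosphonium ion waits for bromide. The fallback changes the mode of activation; it sets out from 18 and returns at 19. Tf2O/pyridine at −78 °C gives the isolable C3 β-triflate F3, a small and much better leaving group. Soluble, non-basic tetrabutylammonium bromide in toluene displaces it at or below room temperature with inversion.

Step 17. The allyl reagent may attack the other carbonyl face, for instance if magnesium is held by O1 after all, which would favour the C1′ epimer. The fallback exchanges the order of the two C–C bond formations; it sets out from 21 and returns at 27. Reagent 26 adds to 21 to give the homoallylic alcohol F4, and Dess–Martin oxidation gives the allyl ketone F5. Reagent 23, made less basic with LaCl3·2LiCl to suppress enolisation, is then added. Because the two carbon groups now arrive in the reverse order, the facial preference that spoiled step 17 delivers 27.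

**Further compounds**

F1 | step 20 | C1′ trimethylsilyl ether of 28 | CC1(C)O[C@](C)([C@@]2(O[Si](C)(C)C)CCC(C)=CC2)[C@H](OCc3ccccc3)C[C@H]1Br
F2 | step 20 | C1′-O-TMS, C5-O-benzyl protected bromochloride | CC1(C)O[C@](C)([C@@]2(O[Si](C)(C)C)CC[C@](C)(Cl)[C@@H](Br)C2)[C@H](OCc3ccccc3)C[C@H]1Br
F3 | step 12 | C3 β-triflate of 18 | CC1(C)O[C@]2(C)CO[C@H](c3ccccc3)O[C@@H]2C[C@@H]1OS(=O)(=O)C(F)(F)F
F4 | step 17 | 1-(oxan-6β-yl)but-3-en-1-ol, both epimers | CC1(C)O[C@](C)(C(O)CC=C)[C@H](OCc2ccccc2)C[C@H]1Br
F5 | step 17 | 1-(oxan-6β-yl)but-3-en-1-one | CC1(C)O[C@](C)(C(=O)CC=C)[C@H](OCc2ccccc2)C[C@H]1Br
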